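## Analysis of the target

Numbering used throughout: in the piperidine ring N1, C2 (bears CH3), C3 (bears the lactone oxygen), C4, C5, C6 (bears the chain). The same numbers with a prime are used for the 2-methyl-Δ1-piperideine (2,3,4,5-tetrahydropyridine) ring, where C2'=N1'.

- Target 19 is a 26-membered head-to-tail macrodiolide with the ring path [O–C3–C4–C5–C6–(CH2)7–C(=O)] taken twice. In each half a two-atom bridge N1–C2 spans C6 and C3 and creates the six-membered ring.
- There are five stereocentres. Two are identical 1,4-pairs, C3(S)/C6(R) and C3'(S)/C6'(R). The fifth is C2(S), which is cis to both neighbours (all-cis piperidine: O axial, CH3 and chain equatorial).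
- The two clusters are separated by seven CH2 groups and an ester, so neither can control the other.
- Both halves have the same skeleton and configuration. They differ only by two hydrogens at N1–C2, so the molecule is pseudo-C2-symmetric.
- The α-acyloxy ketimine is sensitive: enamine tautomerism would epimerise C3', and it can hydrolyse. The secondary amine lies β to an ester oxygen, and both esters are secondary alkyl esters. The imine should therefore appear late and under mild conditions.
- The strategy rests on this feature: in both six-membered rings the lactone oxygen sits on C3, and C3 is bonded to a C2 that carries only CH3 and N1.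
  - The triad O–C3–C2–CH3 is the oxidised form of a branched allylic ester O–CH(R)–CH=CH2, which is the product of adding a carboxylic acid across a terminal allene.
  - The N1 bridge is only the closed form of a δ-amino methyl ketone.
- The difficulty lies in the combination of a large ring, two remote stereoclusters, and a break of symmetry by a single oxidation level.

## Retrosynthetic reasoning

**19 to 18 (C2–H and N1–H of the piperidine ring).** Removing these two hydrogens leads to the C2-symmetric bis-imine 18. This is the one move that makes the pseudo-symmetric target truly symmetric, so everything before it can be done on both halves in the same flask. The forward step must deliver one hydride per molecule to the face of C2=N1 anti to the pseudo-axial C3–O bond. The two imines are homotopic, so this is a statistical desymmetrisation. That price is accepted knowingly: it is paid once, at the end, with recoverable 18, and it replaces a second monomer synthesis and an orthogonal set of protecting groups.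

**18 to 16 (both C2=N1 bonds, two rings).** Each Δ1-piperideine is opened to its δ-amino methyl ketone, masked on nitrogen. Both heterocycles vanish, leaving a monocyclic 26-membered diolide 16 that carries two acetyl groups and two protected amines. The forward reaction only has to free the amines (17); six-ring ketimine formation then follows by itself.

**16 to 15 (both C2=O groups).** Each acetyl group is traced to a vinyl group by a ketone-selective Wacker-type oxidation. This keeps the epimerisable α-acyloxy ketone out of the macrocyclisation and exposes the branched allylic ester retron at C3.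

**15 to two molecules of 13 (both O–C3 bonds).** The cut is at the alkyl–oxygen bond, not at the acyl–oxygen bond. The precursor therefore needs neither a C3 alcohol nor a C3 stereocentre. One rhodium-catalysed operation has to form two C–O bonds, close the 26-membered ring and set C3 and C3'. Monomer 13 has half the carbons and a single stereocentre.

**13 to 9 (nitrogen protection and ester cleavage, via 12 and 11).** The nitrogen must carry no N–H, or it would capture the allyl-metal intermediate or the Pd-activated vinyl group in a small-ring closure. It must not be an azide, because the catalyst carries phosphines. It must also leave under acid without a reductant. A doubly carbamate-protected amine meets all three demands.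

**9 to 7 and 4 (C5–C6 bond).** The bond next to nitrogen is cut so that C6 is set by auxiliary-controlled addition to an aldimine. The whole C7–C15 chain, including the ester, comes from one nine-carbon aldehyde, and C1–C5 come from one five-carbon allenyl halide through 8.

**7 to 5 and 6; 4 to 3 to 1.** Imine condensation gives 7. One-carbon allene homologation of a terminal alkyne (via 2) followed by bromination gives 4.

## Alternatives that were turned down

**Alternative 1:** the textbook route.
- Disconnection: the two acyl–oxygen bonds C(=O)–O(C3) and C(=O)–O(C3').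
- Forward key step: N-Boc-carpamic acid A1 and the azido ketol acid A2, each in complementary protected form, are esterified and deprotected to seco acid A3. A3 is closed by a Yamaguchi-type macrolactonisation. Boc removal and a Staudinger/aza-Wittig closure finish the synthesis.
- Reasons for rejection:
  - The key step forms one C–O bond and no stereocentre.
  - All five stereocentres and one heterocycle must exist beforehand, in two different monomer syntheses.
  - At least four protecting-group operations are needed to enforce the head-to-tail order.
  - The α-ketol of A2 is epimerisable and prone to acyloin-type shifts under basic acyl activation.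
  - The step count is roughly doubled.

**Alternative 2:** carbon–carbon closure far from the lactones, in the middle of one heptamethylene chain.
- Forward key step: ring-closing metathesis of diene A4, then saturation of the new alkene.
- Reasons for rejection:
  - The ring closure itself is safe, but it creates none of the C–O bonds, heterocycles or stereocentres. It only moves the ring closure.
  - A4 needs both halves fully built and differentiated, plus two extra alkenoic acid pieces.
  - The alkene must afterwards be reduced in the presence of an azide or imine, which rules out plain hydrogenation.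

**Alternative 3:** all stereocentres from a flat precursor.
- Disconnection: every ring C–H bond, leading to the achiral bis(pyridin-3-yl ester) macrocycle A5.
- Forward key step: global hydrogenation.
- Reasons for rejection:
  - cis-Hydrogenation would give the all-cis relation within each ring. Nothing fixes the absolute sense or the relation between the two rings (C2 against meso).
  - One ring cannot be halted at the ketimine stage with C6' already set.
  - The aryl esters are activated esters, and the C3–O bond becomes allylic or vinylogous in partly reduced intermediates, which invites hydrogenolysis.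

Key step: step 8

Assumption 1: methyl 9-oxononanoate (5) is treated as a catalogue compound (it is the ozonolysis fragment of methyl oleate).

Assumption 2: the (R,R)-ligand is taken to give the 3S configuration. The sense of induction belongs to the ligand enantiomer and both are available, so the antipode would be used if the sense were the opposite.

## Steps

Step 1
Reactants: 1 but-3-yn-1-ol
Product: 3 penta-3,4-dien-1-ol, via Mannich base 2 (not isolated)
Conditions: (CH2O)n, CuBr (cat.), i-Pr2NH, 1,4-dioxane, reflux
Reagents that add atoms: paraformaldehyde (reacts as formaldehyde), C=O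
Why: Crabbé homologation: a copper-catalysed Mannich reaction gives propargylic amine 2, which fragments by a 1,5-hydride shift (retro-imino-ene) to the terminal allene. The free primary alcohol is tolerated in this reaction type.

Step 2
Reactants: 3 penta-3,4-dien-1-ol
Product: 4 5-bromopenta-1,2-diene
Conditions: CBr4, PPh3, CH2Cl2, 0 °C
Reagents that add atoms: tetrabromomethane, BrC(Br)(Br)Br
Why: Appel reaction, a neutral SN2 displacement at a primary carbon. No cation is formed, so the allene should stay untouched.

Step 3
Reactants: 5 methyl 9-oxononanoate; 6 (R)-2-methylpropane-2-sulfinamide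
Product: 7 methyl (9E)-9-{[(R)-tert-butylsulfinyl]imino}nonanoate
Conditions: CuSO4 (anhydrous), CH2Cl2, rt
Reagents that add atoms: none
Why: Condensation of an unbranched aldehyde with tert-butanesulfinamide over a mild Lewis-acidic drying agent should give only the E-aldimine. No titanium alkoxide is used, so the methyl ester cannot transesterify.

Step 4
Reactants: 4 5-bromopenta-1,2-diene; 7 methyl (9E)-9-{[(R)-tert-butylsulfinyl]imino}nonanoate
Product: 9 methyl (9R)-9-{[(R)-tert-butylsulfinyl]amino}tetradeca-12,13-dienoate, via Grignard reagent 8 (not isolated)
Conditions: 4, Mg, Et2O, rt; then 7, CH2Cl2, −48 °C; aq NH4Cl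
Reagents that add atoms: none
Why: 1,2-Addition of a Grignard reagent to an N-tert-butanesulfinyl aldimine. In a non-coordinating solvent a closed chair transition state (Mg bound to the sulfinyl oxygen, tert-butyl equatorial) directs the alkyl group to the face that gives 9R (= C6) from the (R)-auxiliary. At −48 °C the activated aldimine should react well before the remote methyl ester.

Step 5
Reactants: 9 methyl (9R)-9-{[(R)-tert-butylsulfinyl]amino}tetradeca-12,13-dienoate
Product: 11 methyl (9R)-9-[(tert-butoxycarbonyl)amino]tetradeca-12,13-dienoate, via amine hydrochloride 10 (not isolated)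
Conditions: HCl (4 M in dioxane), MeOH, 0 °C to rt; evaporate; Boc2O, Et3N, CH2Cl2, rt
Reagents that add atoms: di-tert-butyl dicarbonate, CC(C)(C)OC(=O)OC(=O)OC(C)(C)C
Why: Acidic methanolysis of the S–N bond is fast and does not touch C9. A short exposure to cold dilute acid should spare the terminal allene. Standard carbamate formation follows in the same flask.

Step 6
Reactants: 11 methyl (9R)-9-[(tert-butoxycarbonyl)amino]tetradeca-12,13-dienoate
Product: 12 methyl (9R)-9-[bis(tert-butoxycarbonyl)amino]tetradeca-12,13-dienoate
Conditions: Boc2O (excess), DMAP, MeCN, 40 °C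
Reagents that add atoms: di-tert-butyl dicarbonate, CC(C)(C)OC(=O)OC(=O)OC(C)(C)C
Why: DMAP-catalysed acylation of a carbamate N–H to the imidodicarbonate. Removing the last N–H closes off the 5-exo capture of the allyl-rhodium species in step 8 and the 6-exo aminopalladation in step 9.

Step 7
Reactants: 12 methyl (9R)-9-[bis(tert-butoxycarbonyl)amino]tetradeca-12,13-dienoate
Product: 13 (9R)-9-[bis(tert-butoxycarbonyl)amino]tetradeca-12,13-dienoic acid
Conditions: LiOH, THF/H2O, 0 °C to rt; then 1 M HCl to pH 4, 0 °C
Reagents that add atoms: lithium hydroxide, [Li+].[OH-]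
Why: Saponification of an unhindered methyl ester. The imidodicarbonate on a secondary alkyl carbon is shielded and should be attacked much more slowly by hydroxide.

Step 8
Reactants: 13 (9R)-9-[bis(tert-butoxycarbonyl)amino]tetradeca-12,13-dienoic acid (two molecules)
Product: 15 (10R,13S,23R,26S)-10,23-bis[bis(tert-butoxycarbonyl)amino]-13,26-diethenyl-1,14-dioxacyclohexacosane-2,15-dione, via linear head-to-tail dimer 14 (not isolated)
Conditions: [Rh(cod)Cl]2 (5 mol %), (R,R)-cyclopentylidene-DIOP (12 mol %), Cs2CO3 (10 mol %), ClCH2CH2Cl (ca. 0.02 M), 40 °C
Reagents that add atoms: none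
Why: The Rh(I)–diphosphine complex adds the carboxylic O–H, the Rh–H hydrometallates the allene with H going to the central carbon (future C2), and the π-allyl-rhodium carboxylate forms the C–O bond at the substituted allyl terminus (future C3), first between two molecules of 13 to give 14 and then within 14. The closest known reaction type is the Rh/DIOP-catalysed enantioselective addition of carboxylic acids to terminal allenes, including its use for the head-to-tail cyclodimerisation of ω-allenyl carboxylic acids to C2-symmetric 14- to 28-membered diolides, so a 26-membered ring lies inside the known range. The ring is closed in an exo mode, the tethered carboxylate bonding to the internal allyl terminus and leaving the vinyl group outside, while the endo mode (linear allylic ester, 28-membered ring) is suppressed by the branched selectivity of this catalyst. Both new stereocentres (C3 and C3', 13S and 26S) are set by the ligand, since C6 is separated from the reacting terminus by two CH2 groups and should exert no matched or mismatched bias. Because 13 is a single enantiomer, a wrong-face event ends in a diastereomeric macrocycle that can be removed by chromatography. Head-to-tail connectivity needs no control, as each monomer has exactly one acid and one allene. The step needs dimer formation to beat closure of 13 on itself and chain growth, which is addressed by an intermediate concentration and by the strain of a 13-membered ring that would have to hold the bulky N(Boc)2-bearing carbon and a branched ester. The substrate has no N–H and no phosphine-sensitive group, so neither the nitrogen nor the ligand is consumed.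

Step 9
Reactants: 15 (10R,13S,23R,26S)-10,23-bis[bis(tert-butoxycarbonyl)amino]-13,26-diethenyl-1,14-dioxacyclohexacosane-2,15-dione
Product: 16 (10R,13S,23R,26S)-13,26-diacetyl-10,23-bis[bis(tert-butoxycarbonyl)amino]-1,14-dioxacyclohexacosane-2,15-dione
Conditions: Pd(Quinox)Cl2 (cat.), AgSbF6 (cat.), aq t-BuOOH, CH2Cl2, 0 °C to rt
Reagents that add atoms: tert-butyl hydroperoxide, CC(C)(C)OO
Why: Catalyst-controlled Wacker-type oxidation with a peroxide as oxidant. The bidentate ligand overrides the directing effect of the allylic ester oxygen, so protected allylic alcohols give methyl ketones. The conditions are close to neutral, so C3 should keep its configuration.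

Step 10
Reactants: 16 (10R,13S,23R,26S)-13,26-diacetyl-10,23-bis[bis(tert-butoxycarbonyl)amino]-1,14-dioxacyclohexacosane-2,15-dione
Product: 18 C2-symmetric bis-imine macrodiolide (3S,6R,3'S,6'R; both six-membered rings are 2-methyl-Δ1-piperideines), via bis(ammonium trifluoroacetate) 17 (not isolated)
Conditions: TFA/CH2Cl2, 0 °C to rt; evaporate; sat. aq NaHCO3/CH2Cl2, 0 °C
Reagents that add atoms: none
Why: Acidolysis removes all four Boc groups while the α-acyloxy ketones are stable to acid. On cold neutralisation each δ-amino ketone should close to the six-membered ketimine, faster than a seven-membered O-to-N acyl shift. No new stereocentre is formed, and brief cold contact with a weak base limits enamine-mediated epimerisation at C3.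

Step 11
Reactants: 18 C2-symmetric bis-imine macrodiolide
Product: 19 target (2S,3S,6R,3'S,6'R)
Conditions: NaBH(OAc)3 (0.6 equiv), AcOH, CH2Cl2, −20 °C; aq NaHCO3; recovered 18 is resubmitted
Reagents that add atoms: none
Why: Reduction of a cyclic iminium ion by axial hydride attack on the half-chair with the C6 chain pseudo-equatorial and the C3–O bond pseudo-axial. Attack anti to that C–O bond places the C2 methyl equatorial and gives the all-cis (2S) piperidine. The two imines are homotopic, so a one-hydride reagent is used in deficit to hold back double reduction, and the large basicity gap between amine and imine should allow separation and recycling of 18.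

## Compound list

1 | but-3-yn-1-ol | C#CCCO | starting material
2 | 5-(diisopropylamino)pent-3-yn-1-ol | OCCC#CCN(C(C)C)C(C)C | intermediate
3 | penta-3,4-dien-1-ol | OCCC=C=C | intermediate
4 | 5-bromopenta-1,2-diene | BrCCC=C=C | intermediate
5 | methyl 9-oxononanoate | COC(=O)CCCCCCCC=O | starting material
6 | (R)-2-methylpropane-2-sulfinamide | CC(C)(C)[S@@](=O)N | starting material
7 | methyl (9E)-9-{[(R)-tert-butylsulfinyl]imino}nonanoate | CC(C)(C)[S@@](=O)/N=C/CCCCCCCC(=O)OC | intermediate
8 | penta-3,4-dienylmagnesium bromide | Br[Mg]CCC=C=C | intermediate
9 | methyl (9R)-9-{[(R)-tert-butylsulfinyl]amino}tetradeca-12,13-dienoate | COC(=O)CCCCCCC[C@H](CCC=C=C)N[S@](=O)C(C)(C)C | intermediate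
10 | methyl (9R)-9-aminotetradeca-12,13-dienoate hydrochloride | COC(=O)CCCCCCC[C@H](CCC=C=C)[NH3+].[Cl-] | intermediate
11 | methyl (9R)-9-[(tert-butoxycarbonyl)amino]tetradeca-12,13-dienoate | COC(=O)CCCCCCC[C@H](CCC=C=C)NC(=O)OC(C)(C)C | intermediate
12 | methyl (9R)-9-[bis(tert-butoxycarbonyl)amino]tetradeca-12,13-dienoate | COC(=O)CCCCCCC[C@H](CCC=C=C)N(C(=O)OC(C)(C)C)C(=O)OC(C)(C)C | intermediate
13 | (9R)-9-[bis(tert-butoxycarbonyl)amino]tetradeca-12,13-dienoic acid | OC(=O)CCCCCCC[C@H](CCC=C=C)N(C(=O)OC(C)(C)C)C(=O)OC(C)(C)C | intermediate
14 | (9R,12S)-9-[bis(tert-butoxycarbonyl)amino]-12-{[(9R)-9-[bis(tert-butoxycarbonyl)amino]tetradeca-12,13-dienoyl]oxy}tetradec-13-enoic acid | C=C=CCC[C@H](N(C(=O)OC(C)(C)C)C(=O)OC(C)(C)C)CCCCCCCC(=O)O[C@H](C=C)CC[C@H](N(C(=O)OC(C)(C)C)C(=O)OC(C)(C)C)CCCCCCCC(=O)O | intermediate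
15 | (10R,13S,23R,26S)-10,23-bis[bis(tert-butoxycarbonyl)amino]-13,26-diethenyl-1,14-dioxacyclohexacosane-2,15-dione | C=C[C@@H]1CC[C@H](N(C(=O)OC(C)(C)C)C(=O)OC(C)(C)C)CCCCCCCC(=O)O[C@H](C=C)CC[C@H](N(C(=O)OC(C)(C)C)C(=O)OC(C)(C)C)CCCCCCCC(=O)O1 | intermediate
16 | (10R,13S,23R,26S)-13,26-diacetyl-10,23-bis[bis(tert-butoxycarbonyl)amino]-1,14-dioxacyclohexacosane-2,15-dione | CC(=O)[C@@H]1CC[C@H](N(C(=O)OC(C)(C)C)C(=O)OC(C)(C)C)CCCCCCCC(=O)O[C@H](C(C)=O)CC[C@H](N(C(=O)OC(C)(C)C)C(=O)OC(C)(C)C)CCCCCCCC(=O)O1 | intermediate
17 | (10R,13S,23R,26S)-13,26-diacetyl-10,23-diamino-1,14-dioxacyclohexacosane-2,15-dione bis(trifluoroacetate) | CC(=O)[C@@H]1CC[C@H]([NH3+])CCCCCCCC(=O)O[C@H](C(C)=O)CC[C@H]([NH3+])CCCCCCCC(=O)O1.[O-]C(=O)C(F)(F)F.[O-]C(=O)C(F)(F)F | intermediate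
18 | C2-symmetric bis-imine macrodiolide (3S,6R,3'S,6'R) | CC1=N[C@@H]2CCCCCCCC(=O)O[C@H]3CC[C@@H](CCCCCCCC(=O)O[C@H]1CC2)N=C3C | intermediate
19 | target CNP0304114.1 (2S,3S,6R,3'S,6'R) | CC1=N[C@@H]2CCCCCCCC(=O)O[C@H]3CC[C@@H](CCCCCCCC(=O)O[C@H]1CC2)N[C@H]3C | target

## Step count and least certain steps

Total step count: 11. Longest linear sequence: 10 (steps 1, 2 and 4 to 11). The branch from 5 has 9 steps.

**Step 8 (key step).**
- What may go wrong: 13 closes on itself to a 13-membered lactone, or the chain grows beyond the dimer. The intermolecular and the intramolecular event ask for opposite concentration regimes. A second concern is erosion of facial selectivity at C3.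
- Fallback (sets out from 12 and 13, returns at 15): the two C–O bonds are made one at a time.
  - Acid 13 is added slowly to an excess of allenyl ester 12 under the same catalysis, so that the acid meets the allene of 12 rather than that of another molecule of 13. This should give the linear dimer methyl ester F1, and surplus 12 is recovered.
  - The unhindered terminal methyl ester of F1 is cleaved with Me3SnOH in the presence of the hindered secondary allylic ester. This gives seco acid 14, now isolated.
  - 14 is closed at high dilution (syringe pump, about 1 mM) to 15.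

**Step 11.**
- What may go wrong: both imines of one molecule are reduced, or conversion is low. The two sites are homotopic and too far apart to sense each other, so a single pass cannot exceed the statistical limit of one half. Enamine-mediated epimerisation at C3' in the acidic medium is a further risk.
- Fallback (sets out from 10 and 13, returns at 19): the symmetry is broken by orthogonal nitrogen protection and stepwise assembly.
  - Salt 10 is reductively benzylated (PhCHO, NaBH(OAc)3) to the N-benzylamine F2 and capped with CbzCl to the N-benzyl carbamate F3, which has no N–H.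
  - Slow addition of 13 to excess F3 under the conditions of step 8 should give the mixed linear dimer F4.
  - Me3SnOH gives the mixed seco acid F5.
  - High-dilution rhodium-catalysed closure gives the mixed divinyl macrocycle F6.
  - The oxidation of step 9 gives the mixed diketone F7.
  - Hydrogenation over Pd(OH)2/C removes benzyl and Cbz on one half only. The freed amine condenses and is hydrogenated in the same flask to the all-cis piperidine F8. The N(Boc)2 ketone half does not react.
  - The conditions of step 10 then give 19 without any statistical step.

**Step 9.**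
- What may go wrong: the oxidant attacks the terminal carbon (aldehyde formation) under the directing influence of the allylic ester oxygen, or Pd(II) catalyses a 1,3-shift of the allylic ester to the linear isomer, which would widen the ring.
- Fallback (sets out from 15, returns at 16): palladium is avoided.
  - A Mukaiyama hydration (Co(acac)2, PhSiH3, O2), which proceeds by hydrogen-atom transfer with Markovnikov selectivity, should give the bis(secondary alcohol) F9 as a mixture of carbinol epimers.
  - Dess–Martin oxidation under buffered conditions converges this mixture to 16.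

**Step 4.**
- What may go wrong: α-deprotonation of the aliphatic aldimine, attack on the methyl ester, or loss of facial selectivity if the ether co-solvent opens the chelated transition state.
- Fallback (sets out from 4 and 5, returns at 12): the C–N bond is made by inversion instead of by addition to C=N.
  - Bromide 4 is converted via 8 and ZnCl2, with removal of the magnesium salts, into bis(penta-3,4-dienyl)zinc F10.
  - F10 is added to aldehyde 5 under Ti(Oi-Pr)4 and a chiral bis(sulfonamide) catalyst, an ester-tolerant reaction. The ligand enantiomer is chosen to give the (9S)-alcohol F11.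
  - A Mitsunobu reaction with di-tert-butyl iminodicarboxylate inverts C9 and gives 12 directly.

## Further compounds

F1 | step 8 | methyl (9R,12S)-9-[bis(tert-butoxycarbonyl)amino]-12-{[(9R)-9-[bis(tert-butoxycarbonyl)amino]tetradeca-12,13-dienoyl]oxy}tetradec-13-enoate | C=C=CCC[C@H](N(C(=O)OC(C)(C)C)C(=O)OC(C)(C)C)CCCCCCCC(=O)O[C@H](C=C)CC[C@H](N(C(=O)OC(C)(C)C)C(=O)OC(C)(C)C)CCCCCCCC(=O)OC
F2 | step 11 | methyl (9R)-9-(benzylamino)tetradeca-12,13-dienoate | COC(=O)CCCCCCC[C@H](CCC=C=C)NCc1ccccc1
F3 | step 11 | methyl (9R)-9-[benzyl(benzyloxycarbonyl)amino]tetradeca-12,13-dienoate | COC(=O)CCCCCCC[C@H](CCC=C=C)N(Cc1ccccc1)C(=O)OCc1ccccc1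
F4 | step 11 | methyl (9R,12S)-9-[benzyl(benzyloxycarbonyl)amino]-12-{[(9R)-9-[bis(tert-butoxycarbonyl)amino]tetradeca-12,13-dienoyl]oxy}tetradec-13-enoate | C=C=CCC[C@H](N(C(=O)OC(C)(C)C)C(=O)OC(C)(C)C)CCCCCCCC(=O)O[C@H](C=C)CC[C@H](N(Cc1ccccc1)C(=O)OCc1ccccc1)CCCCCCCC(=O)OC
F5 | step 11 | (9R,12S)-9-[benzyl(benzyloxycarbonyl)amino]-12-{[(9R)-9-[bis(tert-butoxycarbonyl)amino]tetradeca-12,13-dienoyl]oxy}tetradec-13-enoic acid | C=C=CCC[C@H](N(C(=O)OC(C)(C)C)C(=O)OC(C)(C)C)CCCCCCCC(=O)O[C@H](C=C)CC[C@H](N(Cc1ccccc1)C(=O)OCc1ccccc1)CCCCCCCC(=O)O
F6 | step 11 | (10R,13S,23R,26S)-10-[bis(tert-butoxycarbonyl)amino]-23-[benzyl(benzyloxycarbonyl)amino]-13,26-diethenyl-1,14-dioxacyclohexacosane-2,15-dione | C=C[C@@H]1CC[C@H](N(C(=O)OC(C)(C)C)C(=O)OC(C)(C)C)CCCCCCCC(=O)O[C@H](C=C)CC[C@H](N(Cc2ccccc2)C(=O)OCc2ccccc2)CCCCCCCC(=O)O1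
F7 | step 11 | (10R,13S,23R,26S)-13,26-diacetyl-10-[bis(tert-butoxycarbonyl)amino]-23-[benzyl(benzyloxycarbonyl)amino]-1,14-dioxacyclohexacosane-2,15-dione | CC(=O)[C@@H]1CC[C@H](N(C(=O)OC(C)(C)C)C(=O)OC(C)(C)C)CCCCCCCC(=O)O[C@H](C(C)=O)CC[C@H](N(Cc2ccccc2)C(=O)OCc2ccccc2)CCCCCCCC(=O)O1
F8 | step 11 | macrodiolide with one all-cis (2S,3S,6R)-piperidine ring and one open N(Boc)2 / acetyl half | CC(=O)[C@@H]1CC[C@H](N(C(=O)OC(C)(C)C)C(=O)OC(C)(C)C)CCCCCCCC(=O)O[C@H]2CC[C@@H](CCCCCCCC(=O)O1)N[C@H]2C
F9 | step 9 | (10R,13S,23R,26S)-10,23-bis[bis(tert-butoxycarbonyl)amino]-13,26-bis(1-hydroxyethyl)-1,14-dioxacyclohexacosane-2,15-dione (carbinol epimers) | CC(O)[C@@H]1CC[C@H](N(C(=O)OC(C)(C)C)C(=O)OC(C)(C)C)CCCCCCCC(=O)O[C@H](C(C)O)CC[C@H](N(C(=O)OC(C)(C)C)C(=O)OC(C)(C)C)CCCCCCCC(=O)O1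
F10 | step 4 | bis(penta-3,4-dienyl)zinc | C=C=CCC[Zn]CCC=C=C
F11 | step 4 | methyl (9S)-9-hydroxytetradeca-12,13-dienoate | COC(=O)CCCCCCC[C@@H](CCC=C=C)O
A1 | alternative 1 | N-Boc-carpamic acid, 8-[(2R,5S,6S)-1-(tert-butoxycarbonyl)-5-hydroxy-6-methylpiperidin-2-yl]octanoic acid | O[C@H]1CC[C@@H](CCCCCCCC(=O)O)N(C(=O)OC(C)(C)C)[C@H]1C
A2 | alternative 1 | (9R,12S)-9-azido-12-hydroxy-13-oxotetradecanoic acid | CC(=O)[C@@H](O)CC[C@H](N=[N+]=[N-])CCCCCCCC(=O)O
A3 | alternative 1 | seco acid, ester of A2 with the C3 hydroxyl of A1 | CC(=O)[C@@H](O)CC[C@H](N=[N+]=[N-])CCCCCCCC(=O)O[C@H]1CC[C@@H](CCCCCCCC(=O)O)N(C(=O)OC(C)(C)C)[C@H]1C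
A4 | alternative 2 | acyclic diene for ring-closing metathesis (N-Boc-piperidine half with hex-5-enoate at C3; azido ketone half with a but-3-enyl stub at C6') | C=CCC[C@@H](N=[N+]=[N-])CC[C@@H](C(C)=O)OC(=O)CCCCCCC[C@@H]1CC[C@H](OC(=O)CCCC=C)[C@H](C)N1C(=O)OC(C)(C)C
A5 | alternative 3 | achiral bis(2-methylpyridin-3-yl ester) macrodiolide | Cc1nc2ccc1OC(=O)CCCCCCCc1ccc(c(C)n1)OC(=O)CCCCCCC2
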